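in all of them: gas 0.90 mM (held)

| run | electrophile | nucleophile | scavenger | remark | time |
|---|---|---|---|---|---|
| Friday's | 10 mM | 0.95 equiv | 0.30 equiv | run made earlier |  |
| Saturday's | 40 mM | 0.95 equiv | 0.30 equiv | run made earlier |  |
| Wednesday's | 20 mM | 0.95 equiv | 0.15 equiv | run made earlier |  |
| flask | 20 mM | 0.950 equiv | 0.300 equiv |  | 12 min |

- Friday's (time / min: electrophile / %, product / %): 2.00: 98.3, 2.7; 4.00: 94.9, 3.7; 6.00: 92.3, 5.9; 8.00: 92.8, 7.5; 10.0: 90.8, 8.5
- Saturday's (time / min: electrophile / %, product / %): 0.833: 96.4, 2.7; 1.33: 95.1, 5.6; 2.50: 91.6, 10.5; 5.00: 85.2, 15.5; 10.0: 77.4, 24.1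
- Wednesday's (time / min: electrophile / %, product / %): 0.833: 99.6, 1.2; 1.33: 98.0, 3.9; 2.50: 96.5, 5.5; 5.00: 91.5, 9.6; 10.0: 84.5, 14.7

(standard deviation of a reading: 1 percentage point)

- acid set free is meant together with its idle adduct
- at the start none of free base is dissolved
- what may be going on: electrophile + nucleophile -> acid set free + product; nucleophile + acid set free <-> protonated nucleophile; acid set free + free base <-> salt of the base; nucleophile <-> dormant form; gas <-> free base; acid set free + free base <-> idle adduct; acid set free + scavenger -> scavenged by-product
- the earlier runs do not show how much of nucleophile is bound; that part of a forecast is a guess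

1. part of the electrophile that has reacted at 12 min
2. share of free nucleophile in free nucleophile and protonated nucleophile together, at 12 min

The easy step came first. Wednesday's run had the flask's charges of electrophile and nucleophile, so I read its early product as a pseudo-first-order rate constant with the whole nucleophile charge free: 5.5% in 2.50 min gave 0.0220 min⁻¹. Its last two product readings, divided by the electrophile remaining, gave 0.0116 min⁻¹ around 7.50 min. I took the electrophile's rate to follow free nucleophile, so the ratio, 52.8%, read as the part of the charge still free then, though a scatter of 1 percentage point makes it rough.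

I assumed that this loss was first-order, at 0.0852 min⁻¹, and that the flask's scavenger, twice Wednesday's, changed nothing. That left 36.0% of the charged nucleophile free at 12 min; I carried this free fraction forward. Summing the rate over that decline gave 15.2% of the electrophile reacted. I then took protonation as instantaneous and complete, so each acid set free sat on a nucleophile: 3.05 mM protonated nucleophile beside 6.83 mM free, a share of 69.2%.

The forecast stood higher on both, at 17.5% and 85%: “The free share is poorly determined, so I guess”.

The flask gave 16.2% and 70.8%. At 12.0 min its dormant form held 5.04 mM, more than the 3.13 mM of protonated nucleophile, and 40% of the charged nucleophile stood free. My free fraction, set beside that protonated nucleophile, gives a share of 68.6%.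

    electrophile + nucleophile → acid set free + product (k = 0.0200 M⁻¹ s⁻¹)
    nucleophile + acid set free ⇌ protonated nucleophile, settled at all times (K = 20000 M⁻¹)
    acid set free + free base ⇌ salt of the base, settled at all times (K = 2000 M⁻¹)
    nucleophile ⇌ dormant form (K = 3.80, k = 6.10 × 10⁻⁴ s⁻¹)
    gas ⇌ free base, rate k5*(csat - [free base]) (kL = 0.00540 s⁻¹)
    acid set free + free base ⇌ idle adduct, settled at all times (K = 350 M⁻¹)
    acid set free + scavenger → scavenged by-product (k = 1.00 M⁻¹ s⁻¹)

For the neighbour flask charged with 0.570 equiv of nucleophile, the same free fraction gives 4.10 mM free, 9.44% of the electrophile reacted, and a share of 68.5%. That neighbour computed to 10.0% and 70.3%, with 39% of its nucleophile free.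

Readings and results were computed from invented constants; scatter was added.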